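The constants used here are made up; what happens was integrated by code.

Over 3.0 h you feed free monomer into a stirred, isothermal flask that already holds initiator and impurity, and at 30 h you ask how long the chains are.

free monomer 0.80 M (fed, over 3.0 h); initiator 4.0 mM; impurity 1.5 mM; time 30 h

    initiator + impurity → spent initiator B (k1 = 1.8 L mol⁻¹ s⁻¹)
    free monomer + initiator → living end + monomer in chains (k2 = 0.0024 L mol⁻¹ s⁻¹)
    free monomer + living end → monomer in chains + living end, rate k3*[living end]*[free monomer] (k3 = 0.056 L mol⁻¹ s⁻¹)
    living end → dead end A (k4 = 1.5 × 10⁻⁴ s⁻¹)

- whether the average number of monomer units in a chain (chains begun, living or dead) reaches 100 by 30 h (yes / no)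
- average number of monomer units in a chain (chains begun, living or dead) at 30 h

- the average divides the monomer in chains by the number of chains begun, living and dead together
- run time (flask): 30 h

- **First instants.** Ignoring what propagation draws off, half of the chains have begun by 0.776 h, and the impurity takes initiator with a half-life of 0.071 h, which is shorter than that. With 1.5 mM of impurity against 4.0 mM of initiator, the impurity is the limiting reagent of that step. So you count on 2.50 mM of chains.
- **Middle.** [free monomer] climbs with the feed, and [initiator] falls as free monomer starts chains. Each living end then lasts 1.85 h on average.
- **The quantity to carry.** Call the exposure the rate constant of propagation times the chains, divided by the rate constant of death, which is 0.933: the natural-log drop in free monomer that those living ends deliver before they die.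
- **First round.** If free monomer met the whole exposure, 60.7% of it would react, giving 194 units per chain.
- **Second round.** Put the birth time back in. Monomer fed after 0.776 h meets a shrinking exposure, down to 0.281 at the end of the feed.
- **End.** Averaged over the feed, this leaves 54.0% of the free monomer unreacted. I commit to 147 units, above 100.
- **Forecast.** The forecast says yes and 150, above my figure, holding that “every chain is dead well before” 30 h.
- **Result.** The flask gives yes, passing 100 at 3.29 h, and 150 at 30 h. The half-life of the living end, 1.3 h, is far shorter than the run, and at 3.00 h the flask held 8.08 × 10⁻⁴ M of living end and 71.8% of its free monomer. That leaves an exposure of 0.302, which takes the free monomer to 53.1%, and the flask shows 53.1% at 30.0 h.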